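**Retrosynthetic overview**

1. Last ring: the ten-membered carbocycle, closed by ring-closing metathesis at C1=C10 (step 14); only the C15 silyl ether is removed afterwards.
2. First ring: the γ-lactone O–C12–C11–C7–C6, closed by the C7–C11 bond. A phosphonoacetate on O6 (C11 donor) opens a C7–C8 epoxide at C7, and formaldehyde olefination in the same flask gives the α-methylene lactone with O8–H free for the isobutyrate.
3. Enabling feature: the 1,4-dioxygen array O=C12–C11–C7–C8–O8 that spans the lactone ring and its C8 oxygen. C11 (α to C12=O) and C7 (α to the C8–O carbon) are of like polarity, so C7 is reversed to an acceptor as an epoxide carbon, with O6 as the tether.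
4. Seco chain from three pieces: (E)-4,4-dimethoxybut-2-enal (C6–C9), ethynyltrimethylsilane plus CO/MeOH (C10, C14, one methylene), and a propargyl silyl ether plus butenyl Grignard (C1–C5, C15).
5. Stereocentres: C9 by asymmetric alkynylation, C6 by ligand-controlled Ni/Cr coupling, C7/C8 by Sharpless epoxidation and its stereospecific opening. Order of ring formation: lactone (step 10), then carbocycle (step 14).

Key step: step 10

Remark: germacrane numbering is used for locants (lactone C12–O–C6, C7–C11, isobutyrate on O8, acetate on O9, CO2Me = C14 on C10, CH2OH = C15 on C4); both ring alkenes are taken as written in the SMILES (C3 cis to C6, C2 cis to C9; 1(10)E,4E by CIP).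

**Route**

Step 1
Reactants: 1 (E)-4,4-dimethoxybut-2-enal; 2 ethynyltrimethylsilane
Product: 4 (3R,4E)-6,6-dimethoxy-1-(trimethylsilyl)hex-4-en-1-yn-3-ol, via alkynylzinc species 3 (not isolated)
Conditions: Me2Zn (3 equiv), ProPhenol ligand (10 mol%, enantiomer giving Si-face addition), Ph3P=O (20 mol%), toluene, 0 °C → rt; aq. NH4Cl
Reagents that add atoms: none
Why: Zinc–ProPhenol-catalysed asymmetric alkynylation adds the alkynylzinc 1,2 to the enal under ligand control (Si face), which should set C9 as 3R in 4.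

Step 2
Reactants: 4 (3R,4E)-6,6-dimethoxy-1-(trimethylsilyl)hex-4-en-1-yn-3-ol
Product: 5 {(3R,4E)-6,6-dimethoxy-3-[(4-methoxybenzyl)oxy]hex-4-en-1-yn-1-yl}trimethylsilane
Conditions: NaH, 4-methoxybenzyl chloride, Bu4NI (cat.), THF/DMF, 0 °C → rt
Reagents that add atoms: 4-methoxybenzyl chloride, COc1ccc(CCl)cc1
Why: Williamson etherification of the alkoxide leaves the stereocentre untouched and gives an O9 group that, unlike an ester or silyl group, cannot migrate to the O8 alkoxide formed in the key step.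

Step 3
Reactants: 5 {(3R,4E)-6,6-dimethoxy-3-[(4-methoxybenzyl)oxy]hex-4-en-1-yn-1-yl}trimethylsilane
Product: 6 1-({[(3R,4E)-6,6-dimethoxyhex-4-en-1-yn-3-yl]oxy}methyl)-4-methoxybenzene
Conditions: K2CO3 (cat.), MeOH, rt
Reagents that add atoms: none
Why: Base-catalysed methanolysis cleaves only the C(sp)–Si bond and frees the terminal alkyne needed for carbonylation.

Step 4
Reactants: 6 1-({[(3R,4E)-6,6-dimethoxyhex-4-en-1-yn-3-yl]oxy}methyl)-4-methoxybenzene
Product: 7 methyl (3R,4E)-6,6-dimethoxy-3-[(4-methoxybenzyl)oxy]-2-methylidenehex-4-enoate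
Conditions: Pd(OAc)2 (1 mol%), 2-(diphenylphosphino)pyridine (4 mol%), MsOH (4 mol%), CO (10 bar), MeOH, 45 °C
Reagents that add atoms: carbon monoxide, [C-]#[O+]; methanol, CO
Why: Palladium/2-pyridylphosphine-catalysed methoxycarbonylation of a terminal alkyne is Markovnikov-selective and should give the 2-substituted acrylate that carries C10, C14 and the methylene later lost in metathesis.

Step 5
Reactants: 7 methyl (3R,4E)-6,6-dimethoxy-3-[(4-methoxybenzyl)oxy]-2-methylidenehex-4-enoate
Product: 8 methyl (3R,4E)-3-[(4-methoxybenzyl)oxy]-2-methylidene-6-oxohex-4-enoate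
Conditions: PPTS (cat.), acetone/H2O (10:1), 40 °C
Reagents that add atoms: water, O
Why: Mild acid hydrolysis of the dimethyl acetal releases the (E)-enal (C6) while the benzyl-type ether, the acrylate and the C9 centre should survive.

Step 6
Reactants: 9 tert-butyldimethyl(prop-2-yn-1-yloxy)silane; 10 but-3-en-1-ylmagnesium bromide
Product: 13 tert-butyl{[(2E)-2-(iodomethylidene)hex-5-en-1-yl]oxy}dimethylsilane, via butenylcopper 11 (not isolated), via alkenylcopper 12 (not isolated)
Conditions: 10, CuBr·SMe2 (1 equiv), Et2O/Me2S, −45 °C; 9, −25 °C; I2, −78 → 0 °C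
Reagents that add atoms: iodine, II
Why: syn-Carbocupration of the terminal alkyne in ether puts the butenyl group on the internal carbon and copper on the terminus cis to it, and iodinolysis with retention gives the iodide whose C–I bond is cis to the butenyl chain (the ring-cis C4=C5 geometry).

Step 7
Reactants: 8 methyl (3R,4E)-3-[(4-methoxybenzyl)oxy]-2-methylidene-6-oxohex-4-enoate; 13 tert-butyl{[(2E)-2-(iodomethylidene)hex-5-en-1-yl]oxy}dimethylsilane
Product: 15 methyl (3R,4E,6S,7E)-8-({[tert-butyl(dimethyl)silyl]oxy}methyl)-6-hydroxy-3-[(4-methoxybenzyl)oxy]-2-methylidenedodeca-4,7,11-trienoate, via alkenylchromium species 14 (not isolated)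
Conditions: CrCl2 (4 equiv), NiCl2 (2 mol%), chiral oxazoline–sulfonamide ligand (4.4 equiv, enantiomer directing Re-face attack), Et3N (4.4 equiv), THF, rt
Reagents that add atoms: none
Why: The Nozaki–Hiyama–Kishi reaction adds the alkenyl iodide 1,2 to the enal with retention of olefin geometry and tolerates the acrylate and ethers, and the chromium-bound chiral ligand should set C6 (6S in 15).

Step 8
Reactants: 15 methyl (3R,4E,6S,7E)-8-({[tert-butyl(dimethyl)silyl]oxy}methyl)-6-hydroxy-3-[(4-methoxybenzyl)oxy]-2-methylidenedodeca-4,7,11-trienoate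
Product: 16 methyl (3S)-3-{(2R,3R)-3-[(1R,2E)-3-({[tert-butyl(dimethyl)silyl]oxy}methyl)-1-hydroxyhepta-2,6-dien-1-yl]oxiran-2-yl}-3-[(4-methoxybenzyl)oxy]-2-methylidenepropanoate
Conditions: Ti(OiPr)4 (0.3 equiv), D-(−)-diisopropyl tartrate (0.36 equiv), t-BuOOH (1.5 equiv), 4 Å MS, CH2Cl2, −20 °C
Reagents that add atoms: tert-butyl hydroperoxide, CC(C)(C)OO
Why: Sharpless asymmetric epoxidation in the matched sense (D-tartrate for this carbinol) should epoxidise only the E-C7=C8 alkene to the erythro epoxy alcohol (7R,8R), since the cis-substituted C4=C5 alkene and the acrylate are slow substrates and any 6-epimer from step 7 is mismatched and left behind.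

Step 9
Reactants: 16 epoxy alcohol (name as in step 8); 17 2-(diethoxyphosphoryl)acetic acid
Product: 18 (1R,2E)-1-[(2R,3R)-3-{(1S)-2-(methoxycarbonyl)-1-[(4-methoxybenzyl)oxy]prop-2-en-1-yl}oxiran-2-yl]-3-({[tert-butyl(dimethyl)silyl]oxy}methyl)hepta-2,6-dien-1-yl 2-(diethoxyphosphoryl)acetate
Conditions: DCC, DMAP (cat.), CH2Cl2, 0 °C → rt
Reagents that add atoms: none
Why: Steglich esterification acylates the only free hydroxyl (O6) under neutral conditions that leave the epoxide intact, placing the C11/C12 unit on the future lactone oxygen.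

Step 10
Reactants: 18 epoxy phosphonoacetate (name as in step 9)
Product: 21 methyl (3S,4S)-4-[(2R,3R)-2-{(1E)-2-({[tert-butyl(dimethyl)silyl]oxy}methyl)hexa-1,5-dien-1-yl}-4-methylidene-5-oxooxolan-3-yl]-4-hydroxy-3-[(4-methoxybenzyl)oxy]-2-methylidenebutanoate, via lithium phosphonate carbanion 19 (not isolated), via phosphono lactone enolate 20 (not isolated)
Conditions: LiHMDS (1.05 equiv), THF (0.01 M), −78 → 45 °C; then (CH2O)n (6 equiv), 0 °C → rt
Reagents that add atoms: formaldehyde (as paraformaldehyde), C=O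
Why: Proposed new method: LiHMDS deprotonates the phosphonoacetate to 19, and the lithium-chelated, phosphoryl-stabilised carbanion C11 attacks C7 of the lithium-activated trans-epoxide in line with the breaking C7–O bond, which closes the γ-lactone ring O–C12–C11–C7–C6 in the 5-exo-tet mode (attack at C8 would be 6-endo); the released O8 alkoxide is at once protonated by the new, more acidic C11–H to give enolate 20, which undergoes Horner–Wadsworth–Emmons olefination with formaldehyde in the same flask to install the C11=C13 methylene. The closest known reaction types are the telescoped intramolecular Michael addition/olefination of phosphonoacetates of γ-hydroxy enones and the intermolecular alkylation of phosphonoacetate anions by epoxides to α-phosphono-γ-lactones; the tethered epoxide variant on a 2,3-epoxy alcohol ester is the part not yet shown. C7 is set by inversion at the epoxide carbon, and because the epoxy alcohol is erythro this gives the 6,7-trans lactone; C8 keeps its C–O bond and configuration, and C11 ends sp2 so its transient configuration does not matter. The step needs C- over O-alkylation, C7 over C8 attack and cyclisation over Michael addition to the acrylate: the soft carbanion and the five-membered ring favour C7, high dilution and the nine-membered alternative disfavour the Michael pathways, and the internal proton transfer to 20 should keep the O8 alkoxide from attacking phosphorus (cyclopropane formation) or C12 (translactonisation).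

Step 11
Reactants: 21 hydroxy α-methylene lactone (name as in step 10)
Product: 22 methyl (3S,4S)-4-[(2R,3S)-2-{(1E)-2-({[tert-butyl(dimethyl)silyl]oxy}methyl)hexa-1,5-dien-1-yl}-4-methylidene-5-oxooxolan-3-yl]-3-[(4-methoxybenzyl)oxy]-2-methylidene-4-[(2-methylpropanoyl)oxy]butanoate
Conditions: isobutyryl chloride, pyridine, DMAP (cat.), CH2Cl2, 0 °C
Reagents that add atoms: isobutyryl chloride, CC(C)C(=O)Cl
Why: Acylation of the only free hydroxyl (O8) under weakly basic conditions should outrun any translactonisation and fixes the isobutyrate where the epoxide oxygen was.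

Step 12
Reactants: 22 isobutyrate (name as in step 11)
Product: 23 methyl (3S,4S)-4-[(2R,3S)-2-{(1E)-2-({[tert-butyl(dimethyl)silyl]oxy}methyl)hexa-1,5-dien-1-yl}-4-methylidene-5-oxooxolan-3-yl]-3-hydroxy-2-methylidene-4-[(2-methylpropanoyl)oxy]butanoate
Conditions: DDQ (1.3 equiv), CH2Cl2/pH 7 buffer (10:1), 0 °C → rt
Reagents that add atoms: none
Why: Oxidative cleavage of the 4-methoxybenzyl ether by DDQ under buffered conditions should free O9 without touching the silyl ether, the esters or the alkenes and without acyl migration.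

Step 13
Reactants: 23 C9 alcohol (name as in step 12)
Product: 24 methyl (3S,4S)-3-(acetyloxy)-4-[(2R,3S)-2-{(1E)-2-({[tert-butyl(dimethyl)silyl]oxy}methyl)hexa-1,5-dien-1-yl}-4-methylidene-5-oxooxolan-3-yl]-2-methylidene-4-[(2-methylpropanoyl)oxy]butanoate
Conditions: Ac2O, pyridine, DMAP (cat.), CH2Cl2, 0 °C
Reagents that add atoms: acetic anhydride, CC(=O)OC(C)=O
Why: Standard acetylation of the allylic O9 hydroxyl gives the C9 acetate with retention, and the small ester also lowers the steric load next to the acrylate for the metathesis.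

Step 14
Reactants: 24 seco diene (name as in step 13)
Product: 25 methyl (3aS,4S,5S,6E,10E,11aR)-5-(acetyloxy)-10-({[tert-butyl(dimethyl)silyl]oxy}methyl)-3-methylidene-4-[(2-methylpropanoyl)oxy]-2-oxo-2,3,3a,4,5,8,9,11a-octahydrocyclodeca[b]furan-6-carboxylate
Conditions: Hoveyda–Grubbs second-generation catalyst (15 mol%, in portions), 1,4-benzoquinone (cat.), toluene (0.5 mM), 100 °C
Reagents that add atoms: none
Why: Ring-closing metathesis should start at the terminal C1 vinyl group and close onto the 2-substituted acrylate to the (E)-enoate, the only geometry the ten-membered ring allows, while closure onto the lactone methylene would need a bridgehead olefin and the trisubstituted C4=C5 alkene is inert.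

Step 15
Reactants: 25 silyl-protected target (name as in step 14)
Product: 26 methyl (3aS,4S,5S,6E,10E,11aR)-5-(acetyloxy)-10-(hydroxymethyl)-3-methylidene-4-[(2-methylpropanoyl)oxy]-2-oxo-2,3,3a,4,5,8,9,11a-octahydrocyclodeca[b]furan-6-carboxylate (target)
Conditions: HF·pyridine, THF/pyridine, 0 °C → rt
Reagents that add atoms: none
Why: Buffered fluoride cleaves the primary allylic silyl ether under conditions that should spare the α-methylene lactone, both esters and the enoate.

**Compound list**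

1 | (E)-4,4-dimethoxybut-2-enal | COC(OC)/C=C/C=O | starting material
2 | ethynyltrimethylsilane | C#C[Si](C)(C)C | starting material
3 | methyl[(trimethylsilyl)ethynyl]zinc | C[Zn]C#C[Si](C)(C)C | intermediate
4 | (3R,4E)-6,6-dimethoxy-1-(trimethylsilyl)hex-4-en-1-yn-3-ol | COC(OC)/C=C/[C@@H](O)C#C[Si](C)(C)C | intermediate
5 | {(3R,4E)-6,6-dimethoxy-3-[(4-methoxybenzyl)oxy]hex-4-en-1-yn-1-yl}trimethylsilane | COC(OC)/C=C/[C@@H](OCc1ccc(OC)cc1)C#C[Si](C)(C)C | intermediate
6 | 1-({[(3R,4E)-6,6-dimethoxyhex-4-en-1-yn-3-yl]oxy}methyl)-4-methoxybenzene | COC(OC)/C=C/[C@@H](OCc1ccc(OC)cc1)C#C | intermediate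
7 | methyl (3R,4E)-6,6-dimethoxy-3-[(4-methoxybenzyl)oxy]-2-methylidenehex-4-enoate | COC(OC)/C=C/[C@@H](OCc1ccc(OC)cc1)C(=C)C(=O)OC | intermediate
8 | methyl (3R,4E)-3-[(4-methoxybenzyl)oxy]-2-methylidene-6-oxohex-4-enoate | O=C/C=C/[C@@H](OCc1ccc(OC)cc1)C(=C)C(=O)OC | intermediate
9 | tert-butyldimethyl(prop-2-yn-1-yloxy)silane | C#CCO[Si](C)(C)C(C)(C)C | starting material
10 | but-3-en-1-ylmagnesium bromide (ether solution) | C=CCC[Mg]Br | starting material
11 | but-3-en-1-ylcopper (MgBr2/SMe2 complex) | C=CCC[Cu] | intermediate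
12 | [(1E)-2-({[tert-butyl(dimethyl)silyl]oxy}methyl)hexa-1,5-dien-1-yl]copper | [Cu]/C=C(/CO[Si](C)(C)C(C)(C)C)CCC=C | intermediate
13 | tert-butyl{[(2E)-2-(iodomethylidene)hex-5-en-1-yl]oxy}dimethylsilane | I/C=C(/CO[Si](C)(C)C(C)(C)C)CCC=C | intermediate
14 | dichloro[(1E)-2-({[tert-butyl(dimethyl)silyl]oxy}methyl)hexa-1,5-dien-1-yl]chromium(III) | Cl[Cr](Cl)/C=C(/CO[Si](C)(C)C(C)(C)C)CCC=C | intermediate
15 | methyl (3R,4E,6S,7E)-8-({[tert-butyl(dimethyl)silyl]oxy}methyl)-6-hydroxy-3-[(4-methoxybenzyl)oxy]-2-methylidenedodeca-4,7,11-trienoate | O[C@H](/C=C(/CO[Si](C)(C)C(C)(C)C)CCC=C)/C=C/[C@@H](OCc1ccc(OC)cc1)C(=C)C(=O)OC | intermediate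
16 | methyl (3S)-3-{(2R,3R)-3-[(1R,2E)-3-({[tert-butyl(dimethyl)silyl]oxy}methyl)-1-hydroxyhepta-2,6-dien-1-yl]oxiran-2-yl}-3-[(4-methoxybenzyl)oxy]-2-methylidenepropanoate (6R,7R,8R,9S) | O[C@H](/C=C(/CO[Si](C)(C)C(C)(C)C)CCC=C)[C@H]1O[C@@H]1[C@@H](OCc1ccc(OC)cc1)C(=C)C(=O)OC | intermediate
17 | 2-(diethoxyphosphoryl)acetic acid | CCOP(=O)(OCC)CC(=O)O | starting material
18 | O6-[2-(diethoxyphosphoryl)acetyl] ester of 16 (6R,7R,8R,9S) | CCOP(=O)(OCC)CC(=O)O[C@H](/C=C(/CO[Si](C)(C)C(C)(C)C)CCC=C)[C@H]1O[C@@H]1[C@@H](OCc1ccc(OC)cc1)C(=C)C(=O)OC | intermediate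
19 | lithium salt of the phosphonoacetate carbanion of 18 | [Li+].CCOP(=O)(OCC)[CH-]C(=O)O[C@H](/C=C(/CO[Si](C)(C)C(C)(C)C)CCC=C)[C@H]1O[C@@H]1[C@@H](OCc1ccc(OC)cc1)C(=C)C(=O)OC | intermediate
20 | lithium enolate of the cyclised α-(diethoxyphosphoryl)-γ-lactone with free O8–H | [Li+].CCOP(=O)(OCC)[C-]1C(=O)O[C@H](/C=C(/CO[Si](C)(C)C(C)(C)C)CCC=C)[C@H]1[C@H](O)[C@@H](OCc1ccc(OC)cc1)C(=C)C(=O)OC | intermediate
21 | methyl (3S,4S)-4-[(2R,3R)-2-{(1E)-2-({[tert-butyl(dimethyl)silyl]oxy}methyl)hexa-1,5-dien-1-yl}-4-methylidene-5-oxooxolan-3-yl]-4-hydroxy-3-[(4-methoxybenzyl)oxy]-2-methylidenebutanoate (trans lactone) | C=C1C(=O)O[C@H](/C=C(/CO[Si](C)(C)C(C)(C)C)CCC=C)[C@H]1[C@H](O)[C@@H](OCc1ccc(OC)cc1)C(=C)C(=O)OC | intermediate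
22 | O8-isobutyrate of 21: methyl (3S,4S)-4-[(2R,3S)-…oxolan-3-yl]-3-[(4-methoxybenzyl)oxy]-2-methylidene-4-[(2-methylpropanoyl)oxy]butanoate | C=C1C(=O)O[C@H](/C=C(/CO[Si](C)(C)C(C)(C)C)CCC=C)[C@H]1[C@H](OC(=O)C(C)C)[C@@H](OCc1ccc(OC)cc1)C(=C)C(=O)OC | intermediate
23 | C9 alcohol: methyl (3S,4S)-4-[(2R,3S)-…oxolan-3-yl]-3-hydroxy-2-methylidene-4-[(2-methylpropanoyl)oxy]butanoate | C=C1C(=O)O[C@H](/C=C(/CO[Si](C)(C)C(C)(C)C)CCC=C)[C@H]1[C@H](OC(=O)C(C)C)[C@@H](O)C(=C)C(=O)OC | intermediate
24 | C9 acetate: methyl (3S,4S)-3-(acetyloxy)-4-[(2R,3S)-…oxolan-3-yl]-2-methylidene-4-[(2-methylpropanoyl)oxy]butanoate | C=C1C(=O)O[C@H](/C=C(/CO[Si](C)(C)C(C)(C)C)CCC=C)[C@H]1[C@H](OC(=O)C(C)C)[C@@H](OC(C)=O)C(=C)C(=O)OC | intermediate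
25 | methyl (3aS,4S,5S,6E,10E,11aR)-5-(acetyloxy)-10-({[tert-butyl(dimethyl)silyl]oxy}methyl)-3-methylidene-4-[(2-methylpropanoyl)oxy]-2-oxo-2,3,3a,4,5,8,9,11a-octahydrocyclodeca[b]furan-6-carboxylate | C=C1C(=O)O[C@@H]2/C=C(/CO[Si](C)(C)C(C)(C)C)CC/C=C(/C(=O)OC)[C@H](OC(C)=O)[C@@H](OC(=O)C(C)C)[C@@H]12 | intermediate
26 | methyl (3aS,4S,5S,6E,10E,11aR)-5-(acetyloxy)-10-(hydroxymethyl)-3-methylidene-4-[(2-methylpropanoyl)oxy]-2-oxo-2,3,3a,4,5,8,9,11a-octahydrocyclodeca[b]furan-6-carboxylate (germacrane numbering 6R,7S,8S,9S) | C=C1C(=O)O[C@@H]2/C=C(/CO)CC/C=C(/C(=O)OC)[C@H](OC(C)=O)[C@@H](OC(=O)C(C)C)[C@@H]12 | target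

**Step count and risks**

Total step count: 15. Longest linear sequence: 14 steps (steps 1–5 and 7–15; step 6 is the side branch).

The three steps most likely to fail:

Step 10 (the labelled step). The tethered carbanion may not reach the in-line trajectory at C7 because the ester stays in its s-trans rotamer, so that O-alkylation by the enolate oxygen, or attack of the O8 alkoxide on phosphorus (phosphoryl migration, then cyclopropane) or on C12 (translactonisation), takes over. The fallback uses known radical chemistry and sets out from 16 and comes back at 22. O6-Propargylation of 16 (propargyl bromide, Ag2O, CH2Cl2) should give the propargyl ether F1. Titanocene(III) chloride (Cp2TiCl2, Zn, THF, rt) should open the epoxide homolytically, and the C7 radical should cyclise 5-exo-dig onto the alkyne to the 3-methylidenetetrahydrofuran alcohol F2, with the two ring substituents trans whatever the C7 configuration of the epoxide. Isobutyrylation (isobutyryl chloride, pyridine) gives the isobutyrate F3. Chromium(VI) oxidation of the ring CH2 that is both allylic and next to oxygen (CrO3·3,5-dimethylpyrazole, CH2Cl2, −20 °C) should then give 22.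

Step 14. Ring closure may be slower than intermolecular metathesis of the terminal alkene (oligomerisation), because a trisubstituted electron-poor olefin has to form within a strained ten-membered ring. The fallback closes the ring through another bond and sets out from 7 and 13 and comes back at 25. Cross-metathesis of the terminal alkene of 13 with the acrylate of 7 (second-generation ruthenium catalyst, CH2Cl2, 40 °C) should give the seco enoate F4, and acetal hydrolysis as in step 5 the enal F5. An intramolecular Nozaki–Hiyama–Kishi reaction (CrCl2, NiCl2 cat., DMSO/THF, high dilution) then closes the ring at C5–C6 to the macrocyclic dienol F6. The conditions of steps 8 to 12 give in turn the macrocyclic epoxy alcohol F7, the phosphonoacetate F8, the hydroxy lactone F9, the isobutyrate F10 and the C9 alcohol F11, and acetylation as in step 13 gives 25. In this variant the epoxide opening is transannular and therefore less certain than in the main route.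

Step 4. The carbonylation may lose regiocontrol, or the acid co-catalyst may ionise the doubly activated (allylic and propargylic) C9 ether. The fallback sets out from 1 and comes back at 7. A Morita–Baylis–Hillman reaction of 1 with methyl acrylate (DABCO, rt) should give the racemic hydroxy acrylate F12. Sharpless kinetic resolution (Ti(OiPr)4, D-(−)-diisopropyl tartrate, t-BuOOH 0.6 equiv, CH2Cl2, −20 °C) should convert the 3S enantiomer into the epoxy alcohol F13 and leave the (3R)-hydroxy acrylate F14. 4-Methoxybenzyl trichloroacetimidate (cat. camphorsulfonic acid, CH2Cl2) then turns F14 into 7.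

Further compounds
F1 | step 10 | O6-(prop-2-yn-1-yl) ether of epoxy alcohol 16 | C#CCO[C@H](/C=C(/CO[Si](C)(C)C(C)(C)C)CCC=C)[C@H]1O[C@@H]1[C@@H](OCc1ccc(OC)cc1)C(=C)C(=O)OC
F2 | step 10 | trans-2,3-disubstituted 4-methylidenetetrahydrofuran with free O8–H (lactone of 21 replaced by the cyclic ether) | C=C1CO[C@H](/C=C(/CO[Si](C)(C)C(C)(C)C)CCC=C)[C@H]1[C@H](O)[C@@H](OCc1ccc(OC)cc1)C(=C)C(=O)OC
F3 | step 10 | O8-isobutyrate of F2 | C=C1CO[C@H](/C=C(/CO[Si](C)(C)C(C)(C)C)CCC=C)[C@H]1[C@H](OC(=O)C(C)C)[C@@H](OCc1ccc(OC)cc1)C(=C)C(=O)OC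
F4 | step 14 | methyl (2E,3R,4E)-2-[(4E)-4-({[tert-butyl(dimethyl)silyl]oxy}methyl)-5-iodopent-4-en-1-ylidene]-6,6-dimethoxy-3-[(4-methoxybenzyl)oxy]hex-4-enoate | I/C=C(/CO[Si](C)(C)C(C)(C)C)CC/C=C(/C(=O)OC)[C@H](OCc1ccc(OC)cc1)/C=C/C(OC)OC
F5 | step 14 | the corresponding C6 enal | I/C=C(/CO[Si](C)(C)C(C)(C)C)CC/C=C(/C(=O)OC)[C@H](OCc1ccc(OC)cc1)/C=C/C=O
F6 | step 14 | ten-membered dienol (ring C1–C10; 6-OH, E-C7=C8, O9 4-methoxybenzyl ether, ring-cis C4=C5 and C1=C10) | O[C@@H]1/C=C(/CO[Si](C)(C)C(C)(C)C)CC/C=C(/C(=O)OC)[C@H](OCc2ccc(OC)cc2)/C=C/1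
F7 | step 14 | its trans-7,8-epoxide (erythro to O6) | O[C@@H]1/C=C(/CO[Si](C)(C)C(C)(C)C)CC/C=C(/C(=O)OC)[C@H](OCc2ccc(OC)cc2)[C@H]2O[C@H]12
F8 | step 14 | O6-[2-(diethoxyphosphoryl)acetate] of F7 | CCOP(=O)(OCC)CC(=O)O[C@@H]1/C=C(/CO[Si](C)(C)C(C)(C)C)CC/C=C(/C(=O)OC)[C@H](OCc2ccc(OC)cc2)[C@H]2O[C@H]12
F9 | step 14 | macrocyclic α-methylene lactone with 8-OH and O9 4-methoxybenzyl ether | C=C1C(=O)O[C@@H]2/C=C(/CO[Si](C)(C)C(C)(C)C)CC/C=C(/C(=O)OC)[C@H](OCc3ccc(OC)cc3)[C@@H](O)[C@@H]12
F10 | step 14 | O8-isobutyrate of F9 | C=C1C(=O)O[C@@H]2/C=C(/CO[Si](C)(C)C(C)(C)C)CC/C=C(/C(=O)OC)[C@H](OCc3ccc(OC)cc3)[C@@H](OC(=O)C(C)C)[C@@H]12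
F11 | step 14 | the C9 alcohol from F10 | C=C1C(=O)O[C@@H]2/C=C(/CO[Si](C)(C)C(C)(C)C)CC/C=C(/C(=O)OC)[C@H](O)[C@@H](OC(=O)C(C)C)[C@@H]12
F12 | step 4 | racemic methyl (4E)-3-hydroxy-6,6-dimethoxy-2-methylidenehex-4-enoate | COC(OC)/C=C/C(O)C(=C)C(=O)OC
F13 | step 4 | methyl 2-{(R)-[(2R,3S)-3-(dimethoxymethyl)oxiran-2-yl](hydroxy)methyl}prop-2-enoate (erythro epoxy alcohol from the 3S enantiomer) | O[C@H](C(=C)C(=O)OC)[C@H]1O[C@@H]1C(OC)OC
F14 | step 4 | methyl (3R,4E)-3-hydroxy-6,6-dimethoxy-2-methylidenehex-4-enoate | COC(OC)/C=C/[C@@H](O)C(=C)C(=O)OC
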